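**Plan**

1. Numbering as in germacranolides: ring C1–C10 (methyls on C4 and C10), lactone O on C6, C7–C11(=C13)–C12(=O).
2. Retrosynthetic cuts, in order: the two oxirane C–O pairs (C1/C10, C4/C5) and the C8 ester; then C7–C11 (lactone ring, from a C6 acrylate and a cis-7,8-epoxide); then C5–C6 (ten-membered ring); then C2–C3, C7=C8 and C9–C10 of the open chain.
3. Forward: the open chain is built from but-2-yn-1-ol (Stille, cross-metathesis, propargylation, carboalumination); the ten-membered ring closes by a chromium/nickel reaction; the γ-lactone closes in the key step; both oxiranes are made last.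
4. Enabling feature: C7 carries the new C–C bond and its neighbour C8 an oxygen, in the relative configuration that rear-side opening of a cis-7,8-epoxide delivers. The lactone oxygen on C6 is a built-in tether that holds an acrylate α-carbon (C11) five atoms from C7. A phosphine makes that carbon nucleophilic, so one isomerisation forms the α-methylene-γ-lactone, sets C7 and frees the C8 hydroxyl.
5. Stereochemistry: C2 from catalyst-controlled propargylation; C7/C8 from Sharpless epoxidation of a (Z)-allylic alcohol; C6 from chelation-controlled reduction next to that epoxide; C7 inverted in the key step; C1, C10, C4, C5 from hydroxyl-directed and peripheral epoxidation of the (Z)- and (E)-alkenes.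

Key step: step 15

Assumption: the enantiomer of the phosphoric acid in step 5 is the one that delivers the (S)-carbinol; it is written as (S)-TRIP and would be exchanged for its antipode if the sense of induction proved opposite.

**Route**

Step 1
Reactants: 1 but-2-yn-1-ol
Product: 3 (Z)-3-iodobut-2-en-1-ol, via cyclic alkenylalanate 2 (not isolated)
Conditions: NaAlH2(OCH2CH2OMe)2 (Red-Al), THF, 0 °C to rt; then I2, −78 °C to 0 °C
Reagents that add atoms: iodine, II
Why: Hydroxyl-directed trans-hydroalumination places aluminium on C3 in a five-membered alkoxy-alanate, and iodinolysis with retention should give only the (Z)-iodoalkene.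

Step 2
Reactants: 3 (Z)-3-iodobut-2-en-1-ol; 4 allyltributylstannane
Product: 5 (Z)-3-methylhexa-2,5-dien-1-ol
Conditions: Pd(PPh3)4 (5 mol %), CuI, CsF, DMF, 45 °C
Reagents that add atoms: none
Why: Stille coupling of an alkenyl iodide with an allylstannane on zerovalent palladium proceeds with retention of alkene geometry, so the allyl group should end cis to CH2OH.

Step 3
Reactants: 5 (Z)-3-methylhexa-2,5-dien-1-ol; 6 (Z)-but-2-ene-1,4-diyl diacetate
Product: 7 (2Z,5Z)-7-hydroxy-5-methylhepta-2,5-dien-1-yl acetate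
Conditions: 6 (3 equiv), Ru(NO3)(=CH-C6H4-2-OiPr)[κ2-C,C-1-(adamantyl)-3-(2,6-diisopropylphenyl)imidazolidin-2-ylidene] (cyclometalated Z-selective Grubbs catalyst, 5 mol %), THF, 35 °C
Reagents that add atoms: none
Why: Z-selective olefin cross-metathesis engages only the monosubstituted alkene (the trisubstituted one is inert) and should transfer the CH–CH2OAc unit of the cis-diacetate with (Z)-geometry.

Step 4
Reactants: 7 (2Z,5Z)-7-hydroxy-5-methylhepta-2,5-dien-1-yl acetate
Product: 8 (2Z,5Z)-5-methyl-7-oxohepta-2,5-dien-1-yl acetate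
Conditions: TEMPO (10 mol %), PhI(OAc)2, CH2Cl2, rt
Reagents that add atoms: none
Why: Oxoammonium oxidation of the primary allylic alcohol stops at the aldehyde and is mild enough to leave the (Z)-enal geometry and the acetate untouched.

Step 5
Reactants: 8 (2Z,5Z)-5-methyl-7-oxohepta-2,5-dien-1-yl acetate; 9 allenylboronic acid pinacol ester
Product: 10 (2Z,5Z,7S)-7-hydroxy-5-methyldeca-2,5-dien-9-yn-1-yl acetate
Conditions: (S)-TRIP (5 mol %), 4 Å MS, toluene, −20 °C
Reagents that add atoms: none
Why: Chiral phosphoric acid-catalysed propargylation (SE2' transfer from the allenylboronate through a closed six-membered transition state, 1,2-addition to the enal) should give the homopropargylic alcohol, the acid enantiomer setting the carbinol (target C2) as S.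

Step 6
Reactants: 10 (2Z,5Z,7S)-7-hydroxy-5-methyldeca-2,5-dien-9-yn-1-yl acetate
Product: 11 (2Z,5Z,7S)-7-[(tert-butyldimethylsilyl)oxy]-5-methyldeca-2,5-dien-9-yn-1-yl acetate
Conditions: TBSCl, imidazole, DMF, rt
Reagents that add atoms: tert-butyldimethylsilyl chloride, CC(C)(C)[Si](C)(C)Cl
Why: Standard silylation of a secondary alcohol, which masks the C2 hydroxyl so that it cannot direct the later epoxidation or be oxidised.

Step 7
Reactants: 11 (2Z,5Z,7S)-7-[(tert-butyldimethylsilyl)oxy]-5-methyldeca-2,5-dien-9-yn-1-yl acetate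
Product: 12 (2Z,5Z,7S)-7-[(tert-butyldimethylsilyl)oxy]-5-methyldeca-2,5-dien-9-yn-1-ol
Conditions: K2CO3, MeOH, 0 °C
Reagents that add atoms: none
Why: Mild transesterification removes the acetate (which would not survive trimethylaluminium) without touching the silyl ether or the terminal alkyne.

Step 8
Reactants: 12 (2Z,5Z,7S)-7-[(tert-butyldimethylsilyl)oxy]-5-methyldeca-2,5-dien-9-yn-1-ol
Product: 14 (2Z,5Z,7S,9E)-7-[(tert-butyldimethylsilyl)oxy]-10-iodo-5,9-dimethyldeca-2,5,9-trien-1-ol, via alkenylalane 13 (not isolated)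
Conditions: Me3Al, Cp2ZrCl2 (20 mol %), H2O (1 equiv), CH2Cl2, −20 °C to rt; then I2, THF, −30 °C
Reagents that add atoms: trimethylaluminium, C[Al](C)C; iodine, II
Why: Zirconium-catalysed syn-carboalumination (Negishi) of the terminal alkyne puts methyl on the internal and aluminium on the terminal carbon, and iodinolysis with retention should give the (E)-iodoalkene, the free hydroxyl being carried as its aluminium alkoxide.

Step 9
Reactants: 14 (2Z,5Z,7S,9E)-7-[(tert-butyldimethylsilyl)oxy]-10-iodo-5,9-dimethyldeca-2,5,9-trien-1-ol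
Product: 15 [(2R,3S)-3-{(2Z,4S,6E)-4-[(tert-butyldimethylsilyl)oxy]-7-iodo-2,6-dimethylhepta-2,6-dien-1-yl}oxiran-2-yl]methanol
Conditions: Ti(OiPr)4, D-(−)-diethyl tartrate, tBuOOH, 4 Å MS, CH2Cl2, −20 °C
Reagents that add atoms: tert-butyl hydroperoxide, CC(C)(C)OO
Why: Sharpless asymmetric epoxidation acts only on the allylic alcohol, and with the D-(−)-tartrate oxygen should be delivered to the face that gives the (2R,3S)-cis-epoxide (target C7 and C8) under reagent control.

Step 10
Reactants: 15 [(2R,3S)-3-{(2Z,4S,6E)-4-[(tert-butyldimethylsilyl)oxy]-7-iodo-2,6-dimethylhepta-2,6-dien-1-yl}oxiran-2-yl]methanol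
Product: 16 (2S,3S)-3-{(2Z,4S,6E)-4-[(tert-butyldimethylsilyl)oxy]-7-iodo-2,6-dimethylhepta-2,6-dien-1-yl}oxirane-2-carbaldehyde
Conditions: Dess–Martin periodinane, NaHCO3, CH2Cl2, 0 °C
Reagents that add atoms: none
Why: Buffered Dess–Martin oxidation converts 2,3-epoxy alcohols into epoxy aldehydes without epimerisation or oxirane opening (the descriptor at C2 changes by priority only).

Step 11
Reactants: 16 (2S,3S)-3-{(2Z,4S,6E)-4-[(tert-butyldimethylsilyl)oxy]-7-iodo-2,6-dimethylhepta-2,6-dien-1-yl}oxirane-2-carbaldehyde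
Product: 17 (1(10)Z,2S,4E,7R,8S)-2-[(tert-butyldimethylsilyl)oxy]-7,8-epoxy-4,10-dimethylcyclodeca-1(10),4-dien-6-ol as both C6 epimers (ring numbered as in the target)
Conditions: CrCl2 (8 equiv), NiCl2 (2 mol %), DMSO/THF, rt, 0.003 M, slow addition
Reagents that add atoms: none
Why: Nozaki–Hiyama–Kishi reaction, in which zerovalent nickel inserts into the C–I bond, the alkenyl group passes to trivalent chromium and adds chemoselectively to the aldehyde, should close the ten-membered ring with retention of the (E)-alkene; C6 is not controlled here and both epimers are carried on.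

Step 12
Reactants: 17 (1(10)Z,2S,4E,7R,8S)-2-[(tert-butyldimethylsilyl)oxy]-7,8-epoxy-4,10-dimethylcyclodeca-1(10),4-dien-6-ol (both C6 epimers)
Product: 18 (1(10)Z,2S,4E,7S,8S)-2-[(tert-butyldimethylsilyl)oxy]-7,8-epoxy-4,10-dimethylcyclodeca-1(10),4-dien-6-one
Conditions: Dess–Martin periodinane, NaHCO3, CH2Cl2, rt
Reagents that add atoms: none
Why: Oxidation of the allylic alcohol merges both C6 epimers into one α,β-epoxy enone.

Step 13
Reactants: 18 (1(10)Z,2S,4E,7S,8S)-2-[(tert-butyldimethylsilyl)oxy]-7,8-epoxy-4,10-dimethylcyclodeca-1(10),4-dien-6-one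
Product: 19 (1(10)Z,2S,4E,6R,7R,8S)-2-[(tert-butyldimethylsilyl)oxy]-7,8-epoxy-4,10-dimethylcyclodeca-1(10),4-dien-6-ol
Conditions: Zn(BH4)2, Et2O, −30 °C
Reagents that add atoms: none
Why: Chelation-controlled 1,2-reduction of an α,β-epoxy ketone, in which zinc bridges the carbonyl and oxirane oxygens and hydride enters from the face away from C8, should give the erythro (6R) epoxy alcohol.

Step 14
Reactants: 19 (1(10)Z,2S,4E,6R,7R,8S)-2-[(tert-butyldimethylsilyl)oxy]-7,8-epoxy-4,10-dimethylcyclodeca-1(10),4-dien-6-ol; 20 acryloyl chloride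
Product: 21 (1(10)Z,2S,4E,6R,7S,8S)-2-[(tert-butyldimethylsilyl)oxy]-7,8-epoxy-4,10-dimethylcyclodeca-1(10),4-dien-6-yl prop-2-enoate
Conditions: Et3N, CH2Cl2, −20 °C to 0 °C
Reagents that add atoms: none
Why: O-Acylation of the secondary alcohol with an acid chloride and a tertiary amine leaves the neighbouring oxirane and all stereocentres untouched.

Step 15
Reactants: 21 (1(10)Z,2S,4E,6R,7S,8S)-2-[(tert-butyldimethylsilyl)oxy]-7,8-epoxy-4,10-dimethylcyclodeca-1(10),4-dien-6-yl prop-2-enoate
Product: 24 (2S,6R,7R,8S)-2-[(tert-butyldimethylsilyl)oxy]-8-hydroxygermacra-1(10)Z,4E,11(13)-trien-12,6-olide, via phosphonium ester enolate 22 (not isolated), via phosphonium alkoxide 23 (not isolated)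
Conditions: PMe3 (1.0 equiv), tBuOH/THF (degassed), rt, 0.01 M
Reagents that add atoms: none
Why: Proposed new method: PMe3 adds reversibly to the acrylate β-carbon (C13) of 21 to give the phosphonium ester enolate 22, whose α-carbon (C11) attacks C7 of the cis-7,8-epoxide from the rear to give 23, and proton transfer from C11 to the C8 alkoxide followed by E1cB loss of PMe3 unveils the exocyclic methylene, so that the whole step is a by-product-free isomerisation. The closest known reaction type is the trialkylphosphine-mediated intramolecular Morita–Baylis–Hillman alkylation of enones by tethered epoxides or allylic halides; new here are the acrylate ester as the latent nucleophile and the formation of a lactone ring. The γ-lactone closes in the 5-exo-tet mode. C7 is set by inversion, the nucleophile being delivered from the C6 oxygen anti to the C7–O bond, which with the erythro (6R,7S) arrangement of 21 gives the trans-fused lactone, while C8 keeps the configuration installed in step 9 and appears as the free hydroxyl. The step needs attack at C7 and not at C8 and needs a single electrophile: the five-membered transition state is favoured over the six-membered one, C1=C10 and C4=C5 are deliberately still alkenes so that no second oxirane competes, and high dilution in a protic medium suppresses Rauhut–Currier oligomerisation and speeds the proton transfer.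

Step 16
Reactants: 24 (2S,6R,7R,8S)-2-[(tert-butyldimethylsilyl)oxy]-8-hydroxygermacra-1(10)Z,4E,11(13)-trien-12,6-olide; 25 angelic acid
Product: 27 (2S,6R,7R,8S)-8-angeloyloxy-2-[(tert-butyldimethylsilyl)oxy]germacra-1(10)Z,4E,11(13)-trien-12,6-olide, via angelic 2,4,6-trichlorobenzoic anhydride 26 (not isolated)
Conditions: 25, 2,4,6-trichlorobenzoyl chloride, Et3N, toluene, rt; then 24, 80 °C
Reagents that add atoms: none
Why: Yamaguchi esterification through the mixed anhydride acylates the C8 hydroxyl with retention at carbon and, run without a nucleophilic amine catalyst, should not isomerise the (Z)-angelate to the tiglate.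

Step 17
Reactants: 27 (2S,6R,7R,8S)-8-angeloyloxy-2-[(tert-butyldimethylsilyl)oxy]germacra-1(10)Z,4E,11(13)-trien-12,6-olide
Product: 28 (2S,6R,7R,8S)-8-angeloyloxy-2-hydroxygermacra-1(10)Z,4E,11(13)-trien-12,6-olide
Conditions: HF·pyridine, pyridine, THF, 0 °C to rt
Reagents that add atoms: none
Why: Buffered fluoride cleavage of the silyl ether is non-basic, so the α-methylene lactone and the angelate should survive.

Step 18
Reactants: 28 (2S,6R,7R,8S)-8-angeloyloxy-2-hydroxygermacra-1(10)Z,4E,11(13)-trien-12,6-olide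
Product: 29 (1R,2S,4R,5R,6S,7R,8S,10S)-8-angeloyloxy-1,10:4,5-diepoxy-2-hydroxygermacr-11(13)-en-12,6-olide (target)
Conditions: mCPBA (2.5 equiv), NaHCO3, CH2Cl2, 0 °C
Reagents that add atoms: 3-chloroperoxybenzoic acid, OOC(=O)c1cccc(Cl)c1
Why: Peracid epoxidation takes only the two electron-rich trisubstituted alkenes; the C2 hydroxyl should direct oxygen to the syn face of the (Z)-C1=C10 bond in its A(1,3)-minimised conformer (Henbest-type, threo, cis-oxirane, 1R,10S), and the (E)-C4=C5 bond should be attacked from its peripheral face, the one on the side of the C6–O bond (4R,5R), as in related trans-fused germacranolides.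

**Compound list**

1 | but-2-yn-1-ol | CC#CCO | starting material
2 | sodium cyclic (Z)-alkenylalanate (2,5-dihydro-1,2-oxaluminole with two 2-methoxyethoxy ligands on aluminium) | CC1=CCO[Al-]1(OCCOC)OCCOC.[Na+] | intermediate
3 | (Z)-3-iodobut-2-en-1-ol | C/C(I)=C/CO | intermediate
4 | allyltributylstannane | C=CC[Sn](CCCC)(CCCC)CCCC | starting material
5 | (Z)-3-methylhexa-2,5-dien-1-ol | C/C(CC=C)=C/CO | intermediate
6 | (Z)-but-2-ene-1,4-diyl diacetate | CC(=O)OC/C=C\COC(C)=O | starting material
7 | (2Z,5Z)-7-hydroxy-5-methylhepta-2,5-dien-1-yl acetate | CC(=O)OC/C=C\C/C(C)=C\CO | intermediate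
8 | (2Z,5Z)-5-methyl-7-oxohepta-2,5-dien-1-yl acetate | CC(=O)OC/C=C\C/C(C)=C\C=O | intermediate
9 | allenylboronic acid pinacol ester | C=C=CB1OC(C)(C)C(C)(C)O1 | starting material
10 | (2Z,5Z,7S)-7-hydroxy-5-methyldeca-2,5-dien-9-yn-1-yl acetate | CC(=O)OC/C=C\C/C(C)=C\[C@@H](O)CC#C | intermediate
11 | (2Z,5Z,7S)-7-[(tert-butyldimethylsilyl)oxy]-5-methyldeca-2,5-dien-9-yn-1-yl acetate | CC(=O)OC/C=C\C/C(C)=C\[C@@H](O[Si](C)(C)C(C)(C)C)CC#C | intermediate
12 | (2Z,5Z,7S)-7-[(tert-butyldimethylsilyl)oxy]-5-methyldeca-2,5-dien-9-yn-1-ol | OC/C=C\C/C(C)=C\[C@@H](O[Si](C)(C)C(C)(C)C)CC#C | intermediate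
13 | (E)-alkenyl(dimethyl)alane from 12, carried as its O-dimethylaluminium alkoxide | C[Al](C)OC/C=C\C/C(C)=C\[C@@H](O[Si](C)(C)C(C)(C)C)C/C(C)=C/[Al](C)C | intermediate
14 | (2Z,5Z,7S,9E)-7-[(tert-butyldimethylsilyl)oxy]-10-iodo-5,9-dimethyldeca-2,5,9-trien-1-ol | OC/C=C\C/C(C)=C\[C@@H](O[Si](C)(C)C(C)(C)C)C/C(C)=C/I | intermediate
15 | [(2R,3S)-3-{(2Z,4S,6E)-4-[(tert-butyldimethylsilyl)oxy]-7-iodo-2,6-dimethylhepta-2,6-dien-1-yl}oxiran-2-yl]methanol | OC[C@H]1O[C@H]1C/C(C)=C\[C@@H](O[Si](C)(C)C(C)(C)C)C/C(C)=C/I | intermediate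
16 | (2S,3S)-3-{(2Z,4S,6E)-4-[(tert-butyldimethylsilyl)oxy]-7-iodo-2,6-dimethylhepta-2,6-dien-1-yl}oxirane-2-carbaldehyde | O=C[C@H]1O[C@H]1C/C(C)=C\[C@@H](O[Si](C)(C)C(C)(C)C)C/C(C)=C/I | intermediate
17 | (1(10)Z,2S,4E,7R,8S)-2-[(tert-butyldimethylsilyl)oxy]-7,8-epoxy-4,10-dimethylcyclodeca-1(10),4-dien-6-ol, both C6 epimers (target numbering) | C1/C(C)=C/C(O)[C@H]2O[C@H]2C/C(C)=C\[C@H]1O[Si](C)(C)C(C)(C)C | intermediate
18 | (1(10)Z,2S,4E,7S,8S)-2-[(tert-butyldimethylsilyl)oxy]-7,8-epoxy-4,10-dimethylcyclodeca-1(10),4-dien-6-one | C1/C(C)=C/C(=O)[C@H]2O[C@H]2C/C(C)=C\[C@H]1O[Si](C)(C)C(C)(C)C | intermediate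
19 | (1(10)Z,2S,4E,6R,7R,8S)-2-[(tert-butyldimethylsilyl)oxy]-7,8-epoxy-4,10-dimethylcyclodeca-1(10),4-dien-6-ol | C1/C(C)=C/[C@@H](O)[C@H]2O[C@H]2C/C(C)=C\[C@H]1O[Si](C)(C)C(C)(C)C | intermediate
20 | acryloyl chloride | C=CC(=O)Cl | starting material
21 | (1(10)Z,2S,4E,6R,7S,8S)-2-[(tert-butyldimethylsilyl)oxy]-7,8-epoxy-4,10-dimethylcyclodeca-1(10),4-dien-6-yl prop-2-enoate | C1/C(C)=C/[C@@H](OC(=O)C=C)[C@H]2O[C@H]2C/C(C)=C\[C@H]1O[Si](C)(C)C(C)(C)C | intermediate
22 | phosphonium ester enolate (PMe3 adduct of 21 at C13, zwitterion) | C1/C(C)=C/[C@@H](OC([O-])=CC[P+](C)(C)C)[C@H]2O[C@H]2C/C(C)=C\[C@H]1O[Si](C)(C)C(C)(C)C | intermediate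
23 | phosphonium alkoxide (trans-fused lactone with C11–CH2–PMe3+ and C8–O−, zwitterion) | C1/C(C)=C/[C@H]2OC(=O)C(C[P+](C)(C)C)[C@@H]2[C@@H]([O-])C/C(C)=C\[C@H]1O[Si](C)(C)C(C)(C)C | intermediate
24 | (2S,6R,7R,8S)-2-[(tert-butyldimethylsilyl)oxy]-8-hydroxygermacra-1(10)Z,4E,11(13)-trien-12,6-olide | C1/C(C)=C/[C@H]2OC(=O)C(=C)[C@@H]2[C@@H](O)C/C(C)=C\[C@H]1O[Si](C)(C)C(C)(C)C | intermediate
25 | angelic acid, (Z)-2-methylbut-2-enoic acid | C/C=C(/C)C(=O)O | starting material
26 | angelic 2,4,6-trichlorobenzoic anhydride | C/C=C(/C)C(=O)OC(=O)c1c(Cl)cc(Cl)cc1Cl | intermediate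
27 | (2S,6R,7R,8S)-8-angeloyloxy-2-[(tert-butyldimethylsilyl)oxy]germacra-1(10)Z,4E,11(13)-trien-12,6-olide | C1/C(C)=C/[C@H]2OC(=O)C(=C)[C@@H]2[C@@H](OC(=O)/C(C)=C\C)C/C(C)=C\[C@H]1O[Si](C)(C)C(C)(C)C | intermediate
28 | (2S,6R,7R,8S)-8-angeloyloxy-2-hydroxygermacra-1(10)Z,4E,11(13)-trien-12,6-olide | C1/C(C)=C/[C@H]2OC(=O)C(=C)[C@@H]2[C@@H](OC(=O)/C(C)=C\C)C/C(C)=C\[C@H]1O | intermediate
29 | (1R,2S,4R,5R,6S,7R,8S,10S)-8-angeloyloxy-1,10:4,5-diepoxy-2-hydroxygermacr-11(13)-en-12,6-olide | C=C1C(=O)O[C@H]2[C@H]1[C@@H](OC(=O)/C(C)=C\C)C[C@]1(C)O[C@@H]1[C@@H](O)C[C@@]1(C)O[C@H]21 | target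

**Step count and risks**

Total step count: 18. Longest linear sequence: 18 steps (the route is linear from 1).

Step 15 (proposed new method). The ester-derived phosphonium enolate may be too weakly nucleophilic or too short-lived, so that intermolecular Rauhut–Currier oligomerisation of the acrylate, or simple return to 21, outruns opening of the oxirane. The fallback sets out from 19 and uses a stoichiometric, stabilised carbanion. Compound 19 is esterified with diethylphosphonoacetic acid (DCC, DMAP, CH2Cl2) to the phosphonoacetate F1. KOtBu (THF, 0 °C to rt) then generates the phosphonate carbanion, which opens the oxirane at C7 in the same 5-exo-tet sense and with the same inversion to give the α-phosphono lactone F2. Addition of aqueous formaldehyde and K2CO3 to the same flask effects Horner–Wadsworth–Emmons methylenation, and the route is rejoined at 24.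

Step 18. Two things may go wrong: acid-promoted transannular attack of the C4=C5 alkene on the first-formed 1,10-oxirane, and erosion of facial selectivity at either alkene when hydroxyl direction and ring shape do not cooperate. The fallback sets out from 27 and reverses the order of the last two operations. The silyl ether 27 is epoxidised with dimethyldioxirane (acetone, 0 °C), a neutral oxidant that leaves no acid and attacks only from the ring periphery, to give the silyl-protected diepoxide F3. Removal of the silyl group (HF·pyridine, pyridine, THF) then returns the route at 29.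

Step 13. Zinc may be unable to bridge the ketone and oxirane oxygens within the ten-membered ring, so that hydride delivery loses its facial selectivity and the C6 epimer predominates. The fallback sets out from 18 and makes that epimer on purpose. A bulky, non-chelating hydride (L-Selectride, THF, −78 °C) gives the (6S)-alcohol F4. Its hydroxyl is then displaced with inversion by acrylic acid under Mitsunobu conditions (PPh3, diisopropyl azodicarboxylate, THF, 0 °C), which installs the ester and corrects C6 in one operation; the route is rejoined at 21.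

**Further compounds**

F1 | step 15 | (1(10)Z,2S,4E,6R,7S,8S)-2-[(tert-butyldimethylsilyl)oxy]-7,8-epoxy-4,10-dimethylcyclodeca-1(10),4-dien-6-yl 2-(diethoxyphosphoryl)acetate | C1/C(C)=C/[C@@H](OC(=O)CP(=O)(OCC)OCC)[C@H]2O[C@H]2C/C(C)=C\[C@H]1O[Si](C)(C)C(C)(C)C
F2 | step 15 | (2S,6R,7R,8S)-2-[(tert-butyldimethylsilyl)oxy]-11-(diethoxyphosphoryl)-8-hydroxy-13-norgermacra-1(10)Z,4E-dien-12,6-olide (C11 epimers) | C1/C(C)=C/[C@H]2OC(=O)C(P(=O)(OCC)OCC)[C@@H]2[C@@H](O)C/C(C)=C\[C@H]1O[Si](C)(C)C(C)(C)C
F3 | step 18 | 2-O-(tert-butyldimethylsilyl) ether of 29 | C=C1C(=O)O[C@H]2[C@H]1[C@@H](OC(=O)/C(C)=C\C)C[C@]1(C)O[C@@H]1[C@@H](O[Si](C)(C)C(C)(C)C)C[C@@]1(C)O[C@H]21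
F4 | step 13 | (1(10)Z,2S,4E,6S,7R,8S)-2-[(tert-butyldimethylsilyl)oxy]-7,8-epoxy-4,10-dimethylcyclodeca-1(10),4-dien-6-ol (C6 epimer of 19) | C1/C(C)=C/[C@H](O)[C@H]2O[C@H]2C/C(C)=C\[C@H]1O[Si](C)(C)C(C)(C)C
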